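Ring atoms are numbered along the SMILES (C1, the chain-bearing cyclobutane CH, to C13, CH–CO2Me). Everything rests on disconnecting the cyclohexene C2–C3=C4–C5–C6–C7 at C2–C3: without C3 it is a five-membered ring (C2, C4, C5, C6, C7), that of commercial bicyclo[3.2.0]hept-2-en-6-one. This cis-fused ring serves as a template: an intramolecular Diels–Alder reaction of a dienoate tethered at C8 onto C5=C6 sets C5, C6, C10 and C13 and closes the cyclopentane and the ester-bearing cyclohexene. The key step then inserts C3 (from Me3SiCHN2) into the C2–C4(=O) bond of the resulting tetracyclic cyclopentanone, which creates the six-membered ring as the last ring and exploits that the C3=C4 olefin lies between two methines; silicon later fixes the olefin position.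

Key step: step 11

Remark: (1S,5R)-bicyclo[3.2.0]hept-2-en-6-one and (E)-1-bromoprop-1-ene are taken to be purchasable as single stereoisomers (the ketone is otherwise available by the established enzymatic resolution of the racemate).
Remark: the rings of the target are called A (cyclobutane C1/C2/C7/C8), B (C2–C7), C (C5/C6/C10–C13) and D (cyclopentane C6–C10); the bicyclic intermediates 6–16 carry bicyclo[3.2.0]heptane locants, whose C1, C2, C3, C4, C5, C6 and C7 become skeleton C2, C4, C5, C6, C7, C8 and C1.

Step 1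
Reactants: 1 7-bromohept-1-ene; 2 (E)-1-bromoprop-1-ene
Product: 4 (E)-10-bromodec-2-ene, via B-(7-bromoheptyl)-9-BBN 3 (not isolated)
Conditions: 9-BBN, THF, 0 °C to rt; then 2, PdCl2(dppf) (cat.), aq. K3PO4, DMF–THF, 50 °C
Reagents that add atoms: none
Why: Anti-Markovnikov hydroboration of the terminal olefin followed by B-alkyl Suzuki–Miyaura coupling, in which Pd(0) inserts into the alkenyl C–Br bond much faster than into the primary alkyl bromide and the E geometry of 2 is retained.

Step 2
Reactants: 4 (E)-10-bromodec-2-ene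
Product: 5 (E)-10-iododec-2-ene
Conditions: NaI, acetone, reflux
Reagents that add atoms: sodium iodide, [Na+].[I-]
Why: Finkelstein halide exchange (SN2) driven by precipitation of NaBr provides the more reactive primary iodide for the enolate alkylation.

Step 3
Reactants: 6 (1S,5R)-bicyclo[3.2.0]hept-2-en-6-one; 5 (E)-10-iododec-2-ene
Product: 8 (1R,5R,7R)-7-exo-[(E)-dec-8-en-1-yl]bicyclo[3.2.0]hept-2-en-6-one, via lithium enolate 7 (not isolated)
Conditions: LDA, THF, −78 °C; then 5, DMPU, −78 to −20 °C
Reagents that add atoms: none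
Why: Enolate alkylation: LDA removes a C7 proton (the bridgehead C5–H would give a ring-fusion enolate) and the iodide attacks the enolate from the convex exo face of the cis-fused bicycle, which sets the C7 stereocentre (skeleton C1) trans to the five-membered ring.

Step 4
Reactants: 8 (1R,5R,7R)-7-exo-[(E)-dec-8-en-1-yl]bicyclo[3.2.0]hept-2-en-6-one; 9 ethyl (triphenylphosphoranylidene)acetate
Product: 10 ethyl 2-[7-exo-((E)-dec-8-en-1-yl)bicyclo[3.2.0]hept-2-en-6-ylidene]acetate
Conditions: toluene, 100 °C
Reagents that add atoms: none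
Why: Wittig olefination of the strained and therefore electrophilic cyclobutanone with a stabilised ylide; both olefin isomers are usable because the next step saturates the double bond.

Step 5
Reactants: 10 ethyl 2-[7-exo-((E)-dec-8-en-1-yl)bicyclo[3.2.0]hept-2-en-6-ylidene]acetate
Product: 11 ethyl 2-[7-exo-((E)-dec-8-en-1-yl)bicyclo[3.2.0]hept-2-en-6-endo-yl]acetate
Conditions: Cu(OAc)2·H2O (cat.), 1,2-bis(diphenylphosphino)benzene (cat.), PhMe2SiH, t-BuOH, toluene, rt
Reagents that add atoms: none
Why: Copper hydride conjugate reduction (Stryker type) is chemoselective for the enoate and transfers hydride to the ring carbon C6 from the convex face, as hydride reagents do on bicyclo[3.2.0]heptan-6-ones, so the CH2CO2Et arm (on skeleton C8) becomes endo and trans to the decenyl chain.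

Step 6
Reactants: 11 ethyl 2-[7-exo-((E)-dec-8-en-1-yl)bicyclo[3.2.0]hept-2-en-6-endo-yl]acetate
Product: 13 ethyl 2-[7-exo-((E)-dec-8-en-1-yl)-2-exo-hydroxybicyclo[3.2.0]hept-3-en-6-endo-yl]acetate, via allylic hydroperoxide 12 (not isolated)
Conditions: O2, tetraphenylporphyrin (cat.), visible light, CH2Cl2, −20 °C; then PPh3, 0 °C
Reagents that add atoms: oxygen (as singlet oxygen), O=O
Why: Schenck ene reaction: singlet oxygen attacks the strained cis-cyclopentene on its exo face and takes the exo hydrogen of the C4 methylene (the bridgehead hydrogen would lead to a strained ring-fusion olefin), which moves the double bond to C3=C4 and places an exo oxygen on C2; PPh3 reduces the hydroperoxide and the carbinol configuration is erased in step 10.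

Step 7
Reactants: 13 ethyl 2-[7-exo-((E)-dec-8-en-1-yl)-2-exo-hydroxybicyclo[3.2.0]hept-3-en-6-endo-yl]acetate
Product: 14 2-[7-exo-((E)-dec-8-en-1-yl)-2-exo-hydroxybicyclo[3.2.0]hept-3-en-6-endo-yl]acetaldehyde
Conditions: DIBAL-H (2.2 equiv), CH2Cl2, −78 °C; Rochelle salt work-up
Reagents that add atoms: none
Why: DIBAL-H half-reduction of the ester at −78 °C stops at the aluminium hemiacetal, which gives the aldehyde on work-up; the free hydroxyl only consumes one equivalent of hydride.

Step 8
Reactants: 14 2-[7-exo-((E)-dec-8-en-1-yl)-2-exo-hydroxybicyclo[3.2.0]hept-3-en-6-endo-yl]acetaldehyde; 15 methyl (E)-4-(diethoxyphosphoryl)but-2-enoate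
Product: 16 methyl (2E,4E)-6-[7-exo-((E)-dec-8-en-1-yl)-2-exo-hydroxybicyclo[3.2.0]hept-3-en-6-endo-yl]hexa-2,4-dienoate
Conditions: 15 (excess), LiHMDS, THF, −78 to 0 °C
Reagents that add atoms: none
Why: Vinylogous Horner–Wadsworth–Emmons olefination with the γ-phosphonocrotonate anion gives the thermodynamically preferred (2E,4E)-dienoate.

Step 9
Reactants: 16 methyl (2E,4E)-6-[7-exo-((E)-dec-8-en-1-yl)-2-exo-hydroxybicyclo[3.2.0]hept-3-en-6-endo-yl]hexa-2,4-dienoate
Product: 17 4-hydroxy-3-nor tetracycle (rings A/C/D of the target plus the five-membered ring C2/C4/C5/C6/C7; OH on the convex face)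
Conditions: toluene (high dilution), BHT, 150 °C, sealed tube
Reagents that add atoms: none
Why: Intramolecular Diels–Alder reaction of a 1,3,8-nonatriene held on a cis-fused bicycle (the reaction type of the endiandric acid cascade): the endo arm can reach only the concave face of the ring olefin and its short tether allows only the exo transition state, so C10–C6 and C13–C5 form cis on that face with trans ring fusion at C6–C10, while the E,E-diene places the ester at C13 cis to C9.

Step 10
Reactants: 17 4-hydroxy-3-nor tetracycle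
Product: 18 4-oxo-3-nor tetracycle (cyclopentanone C2/C4/C5/C6/C7)
Conditions: Dess–Martin periodinane, NaHCO3, CH2Cl2, rt
Reagents that add atoms: none
Why: Dess–Martin oxidation converts the secondary alcohol into the ketone under buffered, non-basic conditions that leave the stereocentres α to the carbonyl groups (C2, C5, C13) untouched.

Step 11
Reactants: 18 4-oxo-3-nor tetracycle
Product: 19 3-trimethylsilyl-4-oxo tetracycle (ring B closed as a cyclohexanone; β-keto silane)
Conditions: Me3SiCHN2, Sc(OTf)3 (cat.), toluene–CH2Cl2, 0 °C to rt; filtration, used crude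
Reagents that add atoms: (trimethylsilyl)diazomethane, C[Si](C)(C)C=[N+]=[N-]
Why: The Lewis acid activates the C4 ketone, the nucleophilic carbon of Me3SiCHN2 adds from the open convex face and the diazonium betaine undergoes a 1,2-shift of the C2–C4 bond with loss of N2, which inserts the CH(SiMe3) unit (C3) between C2 and C4. The closest known reaction type is the Lewis-acid-promoted (Tiffeneau–Demjanov-type) homologation of cycloalkanones with trimethylsilyldiazomethane. Ring B is closed by ring enlargement (cyclopentanone to cyclohexanone through a 1,2-carbon shift; it is not a chain cyclisation, so no Baldwin descriptor applies) and it is formed last, rings A, C and D being in place. The only new stereocentre, the silylated C3, is of no consequence because it becomes sp2 in step 12, and the migrating C2 keeps its configuration because the shift is suprafacial. The step needs chemoselectivity for the ketone over the ester and the olefins, a single insertion and a defined place for the future double bond: the ketone is the only strongly electrophilic carbonyl, the hindered β-keto silane resists a second insertion, and the silyl group marks the inserted carbon, so that migration of C5 instead of C2 would give a regioisomer that leads to the same C3=C4 olefin after steps 12 and 13.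

Step 12
Reactants: 19 3-trimethylsilyl-4-oxo tetracycle
Product: 21 C4 alkenyl nonaflate of the tetracycle (C3=C4), via cesium enolate 20 (not isolated)
Conditions: nonafluorobutanesulfonyl fluoride, CsF (cat.), THF, 0 °C to rt
Reagents that add atoms: nonafluorobutane-1-sulfonyl fluoride, FS(=O)(=O)C(F)(F)C(F)(F)C(F)(F)C(F)(F)F
Why: Fluoride-triggered C-desilylation unveils the enolate specifically between C3 and C4 and it is O-sulfonylated at once by the sulfonyl fluoride (alkenyl nonaflate formation from a silyl precursor), so no strong base comes near the epimerisable C13–H.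

Step 13
Reactants: 21 C4 alkenyl nonaflate of the tetracycle
Product: 22 CNP0133550.1 (target)
Conditions: Pd(OAc)2 (cat.), PPh3, HCO2H, n-Bu3N, DMF, 60 °C
Reagents that add atoms: none
Why: Palladium-catalysed transfer hydrogenolysis of the alkenyl nonaflate (oxidative addition; formate exchange; decarboxylation; reductive elimination) replaces the sulfonate by hydrogen and leaves the C3=C4 and C11=C12 olefins in place.

Compound list
1 | 7-bromohept-1-ene | C=CCCCCCBr | starting material
2 | (E)-1-bromoprop-1-ene | C/C=C/Br | starting material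
3 | B-(7-bromoheptyl)-9-borabicyclo[3.3.1]nonane | BrCCCCCCCB1C2CCCC1CCC2 | intermediate
4 | (E)-10-bromodec-2-ene | C/C=C/CCCCCCCBr | intermediate
5 | (E)-10-iododec-2-ene | C/C=C/CCCCCCCI | intermediate
6 | (1S,5R)-bicyclo[3.2.0]hept-2-en-6-one | C1[C@H]2C=CC[C@H]2C1=O | starting material
7 | lithium enolate of 6 (C6=C7) | [Li]OC1=C[C@H]2C=CC[C@@H]12 | intermediate
8 | (1R,5R,7R)-7-exo-[(E)-dec-8-en-1-yl]bicyclo[3.2.0]hept-2-en-6-one | C/C=C/CCCCCCC[C@@H]1[C@H]2C=CC[C@H]2C1=O | intermediate
9 | ethyl (triphenylphosphoranylidene)acetate | CCOC(=O)C=P(c1ccccc1)(c1ccccc1)c1ccccc1 | starting material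
10 | ethyl 2-[7-exo-((E)-dec-8-en-1-yl)bicyclo[3.2.0]hept-2-en-6-ylidene]acetate (both geometries of the new olefin) | C/C=C/CCCCCCC[C@@H]1[C@H]2C=CC[C@H]2C1=CC(=O)OCC | intermediate
11 | ethyl 2-[7-exo-((E)-dec-8-en-1-yl)bicyclo[3.2.0]hept-2-en-6-endo-yl]acetate | C/C=C/CCCCCCC[C@@H]1[C@H]2C=CC[C@H]2[C@H]1CC(=O)OCC | intermediate
12 | ethyl 2-[7-exo-((E)-dec-8-en-1-yl)-2-exo-hydroperoxybicyclo[3.2.0]hept-3-en-6-endo-yl]acetate | C/C=C/CCCCCCC[C@@H]1[C@H]2[C@H](OO)C=C[C@H]2[C@H]1CC(=O)OCC | intermediate
13 | ethyl 2-[7-exo-((E)-dec-8-en-1-yl)-2-exo-hydroxybicyclo[3.2.0]hept-3-en-6-endo-yl]acetate | C/C=C/CCCCCCC[C@@H]1[C@H]2[C@H](O)C=C[C@H]2[C@H]1CC(=O)OCC | intermediate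
14 | 2-[7-exo-((E)-dec-8-en-1-yl)-2-exo-hydroxybicyclo[3.2.0]hept-3-en-6-endo-yl]acetaldehyde | C/C=C/CCCCCCC[C@@H]1[C@H]2[C@H](O)C=C[C@H]2[C@H]1CC=O | intermediate
15 | methyl (E)-4-(diethoxyphosphoryl)but-2-enoate | CCOP(=O)(OCC)C/C=C/C(=O)OC | starting material
16 | methyl (2E,4E)-6-[7-exo-((E)-dec-8-en-1-yl)-2-exo-hydroxybicyclo[3.2.0]hept-3-en-6-endo-yl]hexa-2,4-dienoate | C/C=C/CCCCCCC[C@@H]1[C@H]2[C@H](O)C=C[C@H]2[C@H]1C/C=C/C=C/C(=O)OC | intermediate
17 | 4-hydroxy-3-nor tetracycle (rings A, C and D of the target; C4 carbinol bridging C2 and C5, OH on the convex face) | C/C=C/CCCCCCC[C@@H]1[C@H]2[C@H](O)[C@@H]3[C@@H]4[C@H]2[C@H]1C[C@H]4C=C[C@H]3C(=O)OC | intermediate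
18 | 4-oxo-3-nor tetracycle (cyclopentanone C2/C4/C5/C6/C7) | C/C=C/CCCCCCC[C@@H]1[C@H]2C(=O)[C@@H]3[C@@H]4[C@H]2[C@H]1C[C@H]4C=C[C@H]3C(=O)OC | intermediate
19 | 3-trimethylsilyl-4-oxo tetracycle (ring B as cyclohexanone; C3 configuration not controlled) | C/C=C/CCCCCCC[C@@H]1[C@H]2C([Si](C)(C)C)C(=O)[C@@H]3[C@@H]4[C@H]2[C@H]1C[C@H]4C=C[C@H]3C(=O)OC | intermediate
20 | cesium C3=C4 enolate of the ring-expanded ketone | C/C=C/CCCCCCC[C@@H]1[C@H]2C=C([O-])[C@@H]3[C@@H]4[C@H]2[C@H]1C[C@H]4C=C[C@H]3C(=O)OC.[Cs+] | intermediate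
21 | C4 alkenyl nonaflate of the tetracycle (C3=C4) | C/C=C/CCCCCCC[C@@H]1[C@H]2C=C(OS(=O)(=O)C(F)(F)C(F)(F)C(F)(F)C(F)(F)F)[C@@H]3[C@@H]4[C@H]2[C@H]1C[C@H]4C=C[C@H]3C(=O)OC | intermediate
22 | CNP0133550.1 | C/C=C/CCCCCCC[C@@H]1[C@H]2C=C[C@@H]3[C@@H]4[C@H]2[C@H]1C[C@H]4C=C[C@H]3C(=O)OC | target

Total step count: 13. Longest linear sequence: 13 steps (from 1 through 5 and 8 to 22; 11 steps from ketone 6).

Steps most likely to fail

Step 6 (photooxygenation). The ene reaction may also take place at the remote trans-olefin of the side chain, and hydrogen abstraction from the bridgehead would give the wrong allylic regioisomer. The fallback oxygenates before the side chain is present. It sets out from 6 and returns at 13. Photooxygenation of 6 and PPh3 reduction should give 2-exo-hydroxybicyclo[3.2.0]hept-3-en-6-one F1. Silylation (TBSCl, imidazole) gives the silyl ether F2. Alkylation of its kinetic C7 enolate with 5 gives the 7-exo-decenyl ketone F3. Wittig reaction with 9 gives the exocyclic enoate F4. Copper hydride reduction gives the silyl ether of 13 F5, and TBAF then releases 13.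

Step 11 (ring expansion). Addition of the diazoalkane to the doubly α-branched ketone may be slow, insertion may repeat, or silicon may be lost or migrate before step 12. The fallback sets out from 18 and returns at 22. Takai–Lombardo methylenation (Zn, CH2Br2, TiCl4) should give the C4 exocyclic methylene compound F6. Hydroxy(tosyloxy)iodobenzene in methanol then induces an oxidative 1,2-shift to the ring-expanded C4 ketone F7. Kinetic enolisation at the new C3 methylene (LiHMDS, −78 °C) and PhNTf2 give the enol triflate F8, which is reduced with Pd(OAc)2/PPh3/HCO2H/n-Bu3N to 22.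

Step 3 (alkylation). Self-condensation and polyalkylation of the strained-ring enolate may outrun the slow SN2 reaction with an unactivated primary iodide. The fallback uses an aza-enolate instead; it sets out from 6 (with 5) and returns at 8. Condensation of 6 with N,N-dimethylhydrazine gives the hydrazone F9. Deprotonation with LDA and alkylation with 5 give the 7-exo-alkylated hydrazone F10, and hydrolysis with aqueous oxalic acid releases 8.

Further compounds
F1 | step 6 | 2-exo-hydroxybicyclo[3.2.0]hept-3-en-6-one | C1[C@H]2[C@H](O)C=C[C@H]2C1=O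
F2 | step 6 | 2-exo-(tert-butyldimethylsilyloxy)bicyclo[3.2.0]hept-3-en-6-one | C1[C@H]2[C@H](O[Si](C)(C)C(C)(C)C)C=C[C@H]2C1=O
F3 | step 6 | 7-exo-[(E)-dec-8-en-1-yl]-2-exo-(tert-butyldimethylsilyloxy)bicyclo[3.2.0]hept-3-en-6-one | C/C=C/CCCCCCC[C@@H]1[C@H]2[C@H](O[Si](C)(C)C(C)(C)C)C=C[C@H]2C1=O
F4 | step 6 | ethyl 2-[7-exo-decenyl-2-exo-(tert-butyldimethylsilyloxy)bicyclo[3.2.0]hept-3-en-6-ylidene]acetate | C/C=C/CCCCCCC[C@@H]1[C@H]2[C@H](O[Si](C)(C)C(C)(C)C)C=C[C@H]2C1=CC(=O)OCC
F5 | step 6 | tert-butyldimethylsilyl ether of 13 | C/C=C/CCCCCCC[C@@H]1[C@H]2[C@H](O[Si](C)(C)C(C)(C)C)C=C[C@H]2[C@H]1CC(=O)OCC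
F6 | step 11 | 4-methylene-3-nor tetracycle | C/C=C/CCCCCCC[C@@H]1[C@H]2C(=C)[C@@H]3[C@@H]4[C@H]2[C@H]1C[C@H]4C=C[C@H]3C(=O)OC
F7 | step 11 | ring-expanded 4-oxo tetracycle (C3 methylene) | C/C=C/CCCCCCC[C@@H]1[C@H]2CC(=O)[C@@H]3[C@@H]4[C@H]2[C@H]1C[C@H]4C=C[C@H]3C(=O)OC
F8 | step 11 | C4 enol triflate of the tetracycle (C3=C4) | C/C=C/CCCCCCC[C@@H]1[C@H]2C=C(OS(=O)(=O)C(F)(F)F)[C@@H]3[C@@H]4[C@H]2[C@H]1C[C@H]4C=C[C@H]3C(=O)OC
F9 | step 3 | N,N-dimethylhydrazone of 6 | C1[C@H]2C=CC[C@H]2C1=NN(C)C
F10 | step 3 | N,N-dimethylhydrazone of 8 | C/C=C/CCCCCCC[C@@H]1[C@H]2C=CC[C@H]2C1=NN(C)C
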